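The route rests on making the depside ester first, on an unhindered alkynoic acid, and growing ring A (the acyl ring) around it last. The feature exploited is the pattern of ring A. C1, which carries the ester carbonyl, is squeezed between C2–OH and the C6 oxopentyl chain, while the oxygens on C2 and C4 are meta to each other. C2–C5 therefore map onto a Brassard diene and C1/C6 onto an alkyne. One Diels–Alder/aromatisation forms two C–C bonds, the benzene ring and its full substitution pattern. The precursor is benzyl olivetolate (ring B) acylated at O4 by 4-(2-propyl-1,3-dioxolan-2-yl)but-2-ynoic acid, the ketal blocking allene and isocoumarin formation.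

Key step: step 8

Remark on the chemistry: ring A is numbered from the carbon bearing the depside carbonyl (C1) and ring B as in olivetolic acid. The ketene acetal geometry of diene 13 is left undefined because both isomers converge on the same arene.

Step 1
Reactants: 1 ethyl 3-oxohexanoate
Product: 2 ethyl 2-(2-propyl-1,3-dioxolan-2-yl)acetate
Conditions: HOCH2CH2OH (2 equiv), p-toluenesulfonic acid monohydrate (p-TsOH·H2O, cat.), toluene, Dean–Stark reflux
Reagents that add atoms: ethylene glycol, OCCO
Why: Acid-catalysed ketalisation with azeotropic removal of water is routine for β-keto esters and masks the ketone that would otherwise make every later alkyne intermediate a base-sensitive β,γ-ynone.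

Step 2
Reactants: 2 ethyl 2-(2-propyl-1,3-dioxolan-2-yl)acetate
Product: 4 2-propyl-2-(prop-2-yn-1-yl)-1,3-dioxolane, via ketal aldehyde 3 (not isolated)
Conditions: i-Bu2AlH (1.1 equiv), CH2Cl2, −78 °C; MeOH quench; then K2CO3, MeC(O)C(N2)P(O)(OMe)2, MeOH, 0 °C to rt; aq potassium sodium tartrate (KNaC4H4O6) work-up
Reagents that add atoms: dimethyl (1-diazo-2-oxopropyl)phosphonate, CC(=O)C(=[N+]=[N-])P(=O)(OC)OC
Why: Low-temperature ester reduction should stop at the aluminium hemiacetal, and the Ohira–Bestmann variant of the Seyferth–Gilbert homologation then converts the liberated aldehyde 3 into the terminal alkyne in the same flask, which spares a β-ketal aldehyde prone to β-elimination from isolation.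

Step 3
Reactants: 4 2-propyl-2-(prop-2-yn-1-yl)-1,3-dioxolane
Product: 6 4-(2-propyl-1,3-dioxolan-2-yl)but-2-ynoic acid, via lithium acetylide 5 (not isolated)
Conditions: n-BuLi (1.05 equiv), THF, −78 °C; dry CO2, −78 to 0 °C; cold 1 M HCl to pH 3, rapid extraction
Reagents that add atoms: carbon dioxide, O=C=O
Why: Deprotonation of the terminal alkyne followed by carboxylation of the lithium acetylide is a standard route to alk-2-ynoic acids, and a brief cold acidification should leave the dioxolane intact.

Step 4
Reactants: 7 olivetol (5-pentylbenzene-1,3-diol)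
Product: 8 olivetolic acid (2,4-dihydroxy-6-pentylbenzoic acid)
Conditions: MeOMgOCO2Me (2 M in DMF, 4 equiv), 120 °C; then cold aq HCl
Reagents that add atoms: methoxymagnesium methyl carbonate, CO[Mg]OC(=O)OC
Why: This Kolbe–Schmitt-type carboxylation passes CO2 from the magnesium reagent to a ring carbon ortho to a phenoxide, and the carbon that is ortho to one oxygen and para to the other should be favoured, the magnesium salicylate chelate holding the product against decarboxylation until the acid quench.

Step 5
Reactants: 8 olivetolic acid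
Product: 9 benzyl olivetolate (benzyl 2,4-dihydroxy-6-pentylbenzoate)
Conditions: BnBr (1.05 equiv), KHCO3 (1.2 equiv), DMF, rt
Reagents that add atoms: benzyl bromide, BrCc1ccccc1
Why: Bicarbonate ionises only the carboxylic acid, so SN2 O-alkylation of the carboxylate gives the benzyl ester while both phenols stay free.

Step 6
Reactants: 6 4-(2-propyl-1,3-dioxolan-2-yl)but-2-ynoic acid; 9 benzyl olivetolate
Product: 10 benzyl 2-hydroxy-6-pentyl-4-{[4-(2-propyl-1,3-dioxolan-2-yl)but-2-ynoyl]oxy}benzoate
Conditions: N,N'-dicyclohexylcarbodiimide (DCC, 1.1 equiv), 4-(dimethylamino)pyridine (DMAP, 5 mol %), CH2Cl2, −10 °C to rt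
Reagents that add atoms: none
Why: Steglich esterification of an unhindered ynoic acid should acylate only the free O4 phenol, since the O2 phenol is locked in a hydrogen bond to the benzyl ester carbonyl, and the low temperature and small charge of 4-(dimethylamino)pyridine limit conjugate addition to the ynoate and its drift to the allenoate.

Step 7
Reactants: 11 methyl (E)-3-methoxybut-2-enoate
Product: 13 1,3-dimethoxy-1-(trimethylsilyloxy)buta-1,3-diene (Brassard diene), via lithium dienolate 12 (not isolated)
Conditions: LiN(i-Pr)2 (1.1 equiv), THF, −78 °C; Me3SiCl (1.2 equiv), −78 °C to rt; pentane, filtration, bulb-to-bulb distillation, used at once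
Reagents that add atoms: chlorotrimethylsilane, C[Si](C)(C)Cl
Why: Kinetic γ-deprotonation of the β-methoxycrotonate gives the extended dienolate, which the hard silicon electrophile traps on oxygen (silyl ketene acetal formation), erasing the E geometry of 11.

Step 8
Reactants: 10 benzyl 2-hydroxy-6-pentyl-4-{[4-(2-propyl-1,3-dioxolan-2-yl)but-2-ynoyl]oxy}benzoate; 13 Brassard diene
Product: 17 benzyl 2-hydroxy-4-({2-hydroxy-4-methoxy-6-[(2-propyl-1,3-dioxolan-2-yl)methyl]benzoyl}oxy)-6-pentylbenzoate, via silyl ether 14 (not isolated), via cycloadduct 15 (not isolated), via bis-silyl depside 16 (not isolated)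
Conditions: a) N,O-bis(trimethylsilyl)acetamide (BSA, 2.5 equiv), toluene, rt, 1 h; b) freshly distilled 13 (3 equiv, two portions), 110 °C, sealed vessel; c) AcOH/THF/H2O (1:8:1), rt
Reagents that add atoms: none
Why: The silyl ketene acetal diene 13 and the electron-poor alkyne of 14 should combine in a normal-electron-demand, strongly polarised [4+2] cycloaddition (asynchronous, at the limit a Mukaiyama–Michael addition followed by closure of the allenolate onto the oxocarbenium carbon), forming the C5–C6 and C1–C2 bonds of ring A. The closest known reaction type is the Diels–Alder/aromatisation of Brassard- and Chan-type 1,1,3-trioxygenated butadienes with 3-alkylpropiolate esters, which gives 6-alkyl resorcylates; the aryl ester is only a new member of that ynoate class. Ring A closes as a six-membered carbocycle by intermolecular [4+2] annulation (four carbons from 13, two from the alkyne), first as 1,4-cyclohexadiene 15, which loses methanol across C2/C5 to give arene 16, and the acetic acid work-up then strips both aryl silyl ethers while leaving the dioxolane. The only new stereocentre, the mixed ketal carbon C2 of 15, forms as a racemate and vanishes on aromatisation, so nothing has to be controlled. Regioselectivity is the one selectivity needed: the CH2 terminus of 13 has the largest HOMO coefficient and the alkyne carbon β to the ester the largest LUMO coefficient, so their union places OH at C2, OMe at C4 and the side chain at C6. The aryloxy ester lowers the alkyne LUMO relative to an alkyl ynoate, and BSA masks the chelated ring B phenol and traps the released methanol, so that neither protonates 13 nor attacks the depside carbonyl.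

Step 9
Reactants: 17 benzyl 2-hydroxy-4-({2-hydroxy-4-methoxy-6-[(2-propyl-1,3-dioxolan-2-yl)methyl]benzoyl}oxy)-6-pentylbenzoate
Product: 18 benzyl glomelliferate (benzyl 2-hydroxy-4-{[2-hydroxy-4-methoxy-6-(2-oxopentyl)benzoyl]oxy}-6-pentylbenzoate)
Conditions: 1 M aq HCl/THF (1:4), 0 °C to rt, stopped at full conversion; pH 7 buffer wash
Reagents that add atoms: water, O
Why: Acid-catalysed ketal hydrolysis of a dialkyl ketone dioxolane runs at or below room temperature, where both esters are inert and enol-lactonisation of the freed ketone onto the aryl ester (isocoumarin closure), which needs heat, base or strong acid, should remain slow.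

Step 10
Reactants: 18 benzyl glomelliferate
Product: 19 glomelliferic acid
Conditions: H2 (1 atm), 10% Pd/C, EtOAc, rt; filtration, crystallisation
Reagents that add atoms: none
Why: Catalytic hydrogenolysis cleaves only the benzylic C–O bond under neutral conditions, so the ketone, the depside ester and the decarboxylation-prone salicylic acid unit of ring B are never exposed to acid, base or heat.

Compound list
1 | ethyl 3-oxohexanoate | CCCC(=O)CC(=O)OCC | starting material
2 | ethyl 2-(2-propyl-1,3-dioxolan-2-yl)acetate | CCCC1(CC(=O)OCC)OCCO1 | intermediate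
3 | 2-(2-propyl-1,3-dioxolan-2-yl)acetaldehyde | CCCC1(CC=O)OCCO1 | intermediate
4 | 2-propyl-2-(prop-2-yn-1-yl)-1,3-dioxolane | C#CCC1(CCC)OCCO1 | intermediate
5 | lithium acetylide of 4, [3-(2-propyl-1,3-dioxolan-2-yl)prop-1-yn-1-yl]lithium | [Li]C#CCC1(CCC)OCCO1 | intermediate
6 | 4-(2-propyl-1,3-dioxolan-2-yl)but-2-ynoic acid | CCCC1(CC#CC(=O)O)OCCO1 | intermediate
7 | olivetol (5-pentylbenzene-1,3-diol) | CCCCCc1cc(O)cc(O)c1 | starting material
8 | olivetolic acid (2,4-dihydroxy-6-pentylbenzoic acid) | CCCCCc1cc(O)cc(O)c1C(=O)O | intermediate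
9 | benzyl olivetolate (benzyl 2,4-dihydroxy-6-pentylbenzoate) | CCCCCc1cc(O)cc(O)c1C(=O)OCc1ccccc1 | intermediate
10 | benzyl 2-hydroxy-6-pentyl-4-{[4-(2-propyl-1,3-dioxolan-2-yl)but-2-ynoyl]oxy}benzoate | CCCCCc1cc(OC(=O)C#CCC2(CCC)OCCO2)cc(O)c1C(=O)OCc1ccccc1 | intermediate
11 | methyl (E)-3-methoxybut-2-enoate | CO/C(C)=C/C(=O)OC | starting material
12 | lithium dienolate of 11, lithium 1,3-dimethoxybuta-1,3-dien-1-olate | C=C(OC)C=C(OC)O[Li] | intermediate
13 | 1,3-dimethoxy-1-(trimethylsilyloxy)buta-1,3-diene (Brassard diene, ketene acetal geometry undefined) | C=C(OC)C=C(OC)O[Si](C)(C)C | intermediate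
14 | benzyl 6-pentyl-4-{[4-(2-propyl-1,3-dioxolan-2-yl)but-2-ynoyl]oxy}-2-[(trimethylsilyl)oxy]benzoate | CCCCCc1cc(OC(=O)C#CCC2(CCC)OCCO2)cc(O[Si](C)(C)C)c1C(=O)OCc1ccccc1 | intermediate
15 | racemic benzyl 4-[({4,6-dimethoxy-2-[(2-propyl-1,3-dioxolan-2-yl)methyl]-6-[(trimethylsilyl)oxy]cyclohexa-1,4-dien-1-yl}carbonyl)oxy]-6-pentyl-2-[(trimethylsilyl)oxy]benzoate | CCCCCc1cc(OC(=O)C2=C(CC3(CCC)OCCO3)CC(OC)=CC2(OC)O[Si](C)(C)C)cc(O[Si](C)(C)C)c1C(=O)OCc1ccccc1 | intermediate
16 | bis(trimethylsilyl) ether of 17 (both phenols silylated) | CCCCCc1cc(OC(=O)c2c(O[Si](C)(C)C)cc(OC)cc2CC2(CCC)OCCO2)cc(O[Si](C)(C)C)c1C(=O)OCc1ccccc1 | intermediate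
17 | benzyl 2-hydroxy-4-({2-hydroxy-4-methoxy-6-[(2-propyl-1,3-dioxolan-2-yl)methyl]benzoyl}oxy)-6-pentylbenzoate | CCCCCc1cc(OC(=O)c2c(O)cc(OC)cc2CC2(CCC)OCCO2)cc(O)c1C(=O)OCc1ccccc1 | intermediate
18 | benzyl glomelliferate (benzyl 2-hydroxy-4-{[2-hydroxy-4-methoxy-6-(2-oxopentyl)benzoyl]oxy}-6-pentylbenzoate) | CCCCCc1cc(OC(=O)c2c(O)cc(OC)cc2CC(=O)CCC)cc(O)c1C(=O)OCc1ccccc1 | intermediate
19 | glomelliferic acid (2-hydroxy-4-{[2-hydroxy-4-methoxy-6-(2-oxopentyl)benzoyl]oxy}-6-pentylbenzoic acid) | CCCCCc1cc(OC(=O)c2c(O)cc(OC)cc2CC(=O)CCC)cc(O)c1C(=O)O | target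

Total step count: 10.
Longest linear sequence: 7 (steps 1, 2, 3, 6, 8, 9, 10). Steps 4–5 and step 7 are side branches.

Steps most likely to fail

Step 8.
- **Risk:** The alkyne is activated by one ester only and carries a neopentyl-like ketal side chain, so cycloaddition may be slower than thermal decay or protonation of the diene. Acyl transfer from the activated aryl ester to the ketene acetal or to liberated methanol could also cut the depside bond.
- **Fallback:** The order of events is reversed, so that ring A is built on a simple ester and the hindered ester bond is made afterwards by classical depside coupling. Setting out from 6, alkylation with BnBr/KHCO3 in DMF gives benzyl 4-(2-propyl-1,3-dioxolan-2-yl)but-2-ynoate F1. This robust ester can be heated hard with 13 (neat or in toluene, 110–140 °C, then AcOH/THF/H2O) to give benzyl 2-hydroxy-4-methoxy-6-[(2-propyl-1,3-dioxolan-2-yl)methyl]benzoate F2. Hydrogenolysis (H2, 10% Pd/C, EtOAc) releases 2-hydroxy-4-methoxy-6-[(2-propyl-1,3-dioxolan-2-yl)methyl]benzoic acid F3. Condensing F3 with 9 using DCC in toluene comes back to the route at 17.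

Step 9.
- **Risk:** As soon as the ketone is free, its enol may attack the neighbouring aryl ester carbonyl under the acidic conditions. That would expel the ring B phenol, giving isocoumarin closure with loss of the depside. Stopping early leaves ketal behind.
- **Fallback:** No acid step follows ring formation, because the ketone is carried as an o-xylylene ketal that falls off by hydrogenolysis.
  - Setting out from 1, ketalisation with 1,2-benzenedimethanol (p-TsOH·H2O, toluene, Dean–Stark) gives ethyl 2-(3-propyl-1,5-dihydro-2,4-benzodioxepin-3-yl)acetate F4.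
  - The reduction/homologation of step 2 passes through 2-(3-propyl-1,5-dihydro-2,4-benzodioxepin-3-yl)acetaldehyde F5 to 3-propyl-3-(prop-2-yn-1-yl)-1,5-dihydro-2,4-benzodioxepine F6.
  - n-BuLi/CO2 with a short cold acidification gives 4-(3-propyl-1,5-dihydro-2,4-benzodioxepin-3-yl)but-2-ynoic acid F7.
  - DCC coupling with 9 gives benzyl 2-hydroxy-6-pentyl-4-{[4-(3-propyl-1,5-dihydro-2,4-benzodioxepin-3-yl)but-2-ynoyl]oxy}benzoate F8.
  - The BSA/diene protocol with 13 gives benzyl 2-hydroxy-4-({2-hydroxy-4-methoxy-6-[(3-propyl-1,5-dihydro-2,4-benzodioxepin-3-yl)methyl]benzoyl}oxy)-6-pentylbenzoate F9.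
  - A single neutral hydrogenolysis (H2, 10% Pd/C, THF/EtOAc) then cleaves the benzyl ester and both benzylic C–O bonds of the ketal and comes back to the route at 19.

Step 4.
- **Risk:** Carboxylation may compete at the carbon between the two hydroxyls, conversion may stall, and the product may lose CO2 again during the hot reaction or the quench.
- **Fallback:** Direct carboxylation is replaced by formylation and oxidation. Setting out from 7, Vilsmeier–Haack formylation (POCl3, DMF, 0 °C to rt, aqueous hydrolysis) attacks the position para to one hydroxyl and gives 2,4-dihydroxy-6-pentylbenzaldehyde F10. Lindgren–Pinnick oxidation (NaClO2, NaH2PO4, H2NSO3H as chlorine scavenger, dioxane/H2O) then comes back to the route at 8.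

Further compounds
F1 | step 8 | benzyl 4-(2-propyl-1,3-dioxolan-2-yl)but-2-ynoate | CCCC1(CC#CC(=O)OCc2ccccc2)OCCO1
F2 | step 8 | benzyl 2-hydroxy-4-methoxy-6-[(2-propyl-1,3-dioxolan-2-yl)methyl]benzoate | CCCC1(Cc2cc(OC)cc(O)c2C(=O)OCc2ccccc2)OCCO1
F3 | step 8 | 2-hydroxy-4-methoxy-6-[(2-propyl-1,3-dioxolan-2-yl)methyl]benzoic acid | CCCC1(Cc2cc(OC)cc(O)c2C(=O)O)OCCO1
F4 | step 9 | ethyl 2-(3-propyl-1,5-dihydro-2,4-benzodioxepin-3-yl)acetate | CCCC1(CC(=O)OCC)OCc2ccccc2CO1
F5 | step 9 | 2-(3-propyl-1,5-dihydro-2,4-benzodioxepin-3-yl)acetaldehyde | CCCC1(CC=O)OCc2ccccc2CO1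
F6 | step 9 | 3-propyl-3-(prop-2-yn-1-yl)-1,5-dihydro-2,4-benzodioxepine | C#CCC1(CCC)OCc2ccccc2CO1
F7 | step 9 | 4-(3-propyl-1,5-dihydro-2,4-benzodioxepin-3-yl)but-2-ynoic acid | CCCC1(CC#CC(=O)O)OCc2ccccc2CO1
F8 | step 9 | benzyl 2-hydroxy-6-pentyl-4-{[4-(3-propyl-1,5-dihydro-2,4-benzodioxepin-3-yl)but-2-ynoyl]oxy}benzoate | CCCCCc1cc(OC(=O)C#CCC2(CCC)OCc3ccccc3CO2)cc(O)c1C(=O)OCc1ccccc1
F9 | step 9 | benzyl 2-hydroxy-4-({2-hydroxy-4-methoxy-6-[(3-propyl-1,5-dihydro-2,4-benzodioxepin-3-yl)methyl]benzoyl}oxy)-6-pentylbenzoate | CCCCCc1cc(OC(=O)c2c(O)cc(OC)cc2CC2(CCC)OCc3ccccc3CO2)cc(O)c1C(=O)OCc1ccccc1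
F10 | step 4 | 2,4-dihydroxy-6-pentylbenzaldehyde | CCCCCc1cc(O)cc(O)c1C=O
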